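The numbers of this flask were chosen freely; the run is a simulation.

Raising the partner from cedar to oak looks like a gain in speed of 4.00 times, but partner enters just one term of a sum of waiting times.

| setting | cedar | elm | oak |
|---|---|---|---|
| substrate | 0.50 mM | 0.50 mM | 0.50 mM |
| partner | 1.50 equiv | 3.00 equiv | 6.00 equiv |
| free catalyst | 0.5 mol% | 0.5 mol% | 0.5 mol% |
| time | 12 s | 12 s | 12 s |

    partner + free catalyst ⇌ catalyst intermediate A (K1 = 980 M⁻¹, k1 = 51000 M⁻¹ s⁻¹)
    catalyst intermediate A → by-product + catalyst intermediate B (k2 = 47 s⁻¹)
    substrate + catalyst intermediate B → catalyst intermediate C (k3 = 5.6 × 10⁶ M⁻¹ s⁻¹)
    catalyst intermediate C ⇌ catalyst intermediate D (K4 = 0.12, k4 = 410 s⁻¹)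
    catalyst intermediate D → free catalyst + target (k5 = 230 s⁻¹)
    substrate + target → side product (k6 = 420 M⁻¹ s⁻¹)

- percentages count the substrate that a species holds: one side product counts as two
- run time (cedar): 12 s

1. which of these there is most of at the end, counted by the substrate in it, cedar (target / catalyst intermediate C / substrate / side product)
2. which of these there is most of at the end, counted by the substrate in it, elm (target / catalyst intermediate C / substrate / side product)
3. which of these there is most of at the end, counted by the substrate in it, oak (target / catalyst intermediate C / substrate / side product)
4. the largest of these amounts at the end, in percent of the substrate charged, cedar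
5. the largest of these amounts at the end, in percent of the substrate charged, elm
6. the largest of these amounts at the end, in percent of the substrate charged, oak

One round of the catalyst is a sum of waits. Summed over its visits, catalyst intermediate A costs 0.0213 s per round. Catalyst intermediate D falls back to catalyst intermediate C 14.9 times for each release of target, so that fast step stands near equilibrium and the C/D pool empties at 25.9 s⁻¹. With the stay in D, the pool costs 0.0430 s. Free catalyst is captured by partner, but just 47.5% of A goes forward, so each capture is counted at that share. Catalyst intermediate B waits 3.57 × 10⁻⁴ s at charged substrate, far less than A, so near that charge the turnover flow is close to zero order in substrate.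

Summed at the charges:

cedar: 0.120 s

elm: 0.0922 s

oak: 0.0784 s

This turnover time, the wait of one catalyst through a full round, turns each setting into an estimate of speed.

Partner: from cedar to oak the flow rises 1.53 times, less than the partner does.

Loading: the flow is catalyst charged over turnover time, and that time holds no loading, so turnovers scale straight with it while partner and substrate stand near their charges.

Time: turnovers grow with the run. At the starting flow, held over 12 s, they come to 50.1% of the substrate in cedar, 65.1% in elm and 76.5% in oak. Each turnover consumes a partner and a substrate, and these figures take no account of that.

Substrate: at its charge, target lasts 4.76 s, shorter than the run. Turnovers equal target plus side events, and each side event shows as two substrates in side product. The reckoning stops at that sum; the split needs stepping.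

The forecast starts from the same sum, “Each catalyst turnover takes a summed time”, and steps the split by hand. It names side product at 42% for cedar, side product at 46% for elm and target at 51% for oak.

The flasks give side product at 41.9% in cedar, side product at 46.1% in elm and target at 51.8% in oak. In elm at 5.84 s, target is made 2.07 times faster than it is used up, each step taken net. Elm's turnover time carries to the elm neighbour with free catalyst cut to 0.12 mol%, partner and substrate as in elm: that loading, over 0.0922 s, across 12 s, gives 0.0781 mM of turnovers. That neighbour holds 0.0775 mM of by-product, one per turnover, at 12.0 s.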